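**Strategy**

Ring A is a resorcylate whose carboxyl carbon is also the depside carbonyl, so the ester carbon and the six ring A carbons are one 3,5,7-trioxo acyl chain. Everything rests on disconnecting the aryl ester C–O bond together with the ring A bond between C1 (ester-bearing) and C6 (pentyl-bearing). In one operation a diketo-dioxinone loses acetone, the ring B phenol captures the resulting acylketene, and the triketo aryl ester closes by aldol addition and dehydrates to the 2,4-dihydroxy-6-pentylbenzoate, so that no hindered 2,6-disubstituted benzoic acid has to be esterified. The precursors are linear 2,2-dimethyl-6-(2,4-dioxononyl)-1,3-dioxin-4-one and tert-butyl 4-hydroxy-2-methoxy-6-propylbenzoate.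

Key step: step 6

Assumption: N-methoxy-N-methylhexanamide (3) is taken as a catalogue reagent; it is otherwise one operation from hexanoyl chloride and N,O-dimethylhydroxylamine hydrochloride.

The target has no stereocentre, so nothing has to be set or protected from scrambling.

**Route**

Step 1
Reactants: 1 2,2,6-trimethyl-4H-1,3-dioxin-4-one
Product: 2 2,2-dimethyl-6-(2-oxopropyl)-4H-1,3-dioxin-4-one
Conditions: 1 (2 equiv), LiN(SiMe3)2 (2 equiv), THF, −78 °C; then AcCl (1 equiv), −78 °C; aq. HCl
Reagents that add atoms: acetyl chloride, CC(Cl)=O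
Why: The dienolate of the dioxinone should be C-acylated at the exocyclic (gamma) carbon in a crossed Claisen condensation, the second equivalent of dienolate taking up the acidic proton of the product.

Step 2
Reactants: 2 2,2-dimethyl-6-(2-oxopropyl)-4H-1,3-dioxin-4-one; 3 N-methoxy-N-methylhexanamide
Product: 4 2,2-dimethyl-6-(2,4-dioxononyl)-4H-1,3-dioxin-4-one
Conditions: LiN(iPr)2 (2.2 equiv), THF, −78 °C; then 3, −78 to −20 °C; aq. HCl
Reagents that add atoms: none
Why: Double deprotonation gives a dianion whose terminal (methyl-derived) carbon is the most nucleophilic site and should add to the Weinreb amide, whose chelated tetrahedral adduct prevents over-addition (Claisen-type acylation of a 1,3-dicarbonyl dianion, Weinreb ketone synthesis).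

Step 3
Reactants: 5 2-methoxy-6-methylbenzoic acid
Product: 6 2-methoxy-6-propylbenzoic acid
Conditions: LiN(iPr)2 (2.2 equiv), THF, −78 to 0 °C; then EtI, −78 °C to rt; aq. HCl
Reagents that add atoms: iodoethane, CCI
Why: Lateral (benzylic) lithiation of the carboxylate gives a dianion that should be alkylated at the benzylic carbon by SN2 displacement of iodide.

Step 4
Reactants: 6 2-methoxy-6-propylbenzoic acid
Product: 7 tert-butyl 2-methoxy-6-propylbenzoate
Conditions: Cl3CC(=NH)OtBu, BF3·OEt2 (cat.), CH2Cl2–cyclohexane, rt
Reagents that add atoms: tert-butyl 2,2,2-trichloroacetimidate, CC(C)(C)OC(=N)C(Cl)(Cl)Cl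
Why: Acid-catalysed esterification with a trichloroacetimidate proceeds by O-alkylation of the carboxylic acid, so the two ortho substituents that block attack at the acyl carbon should not matter.

Step 5
Reactants: 7 tert-butyl 2-methoxy-6-propylbenzoate
Product: 9 tert-butyl 4-hydroxy-2-methoxy-6-propylbenzoate, via aryl pinacol boronate 8 (not isolated)
Conditions: [Ir(OMe)(cod)]2 (cat.), 4,4′-di-tert-butyl-2,2′-bipyridine (cat.), B2pin2 (1 equiv), THF, 80 °C; then KHSO5 (as 2KHSO5·KHSO4·K2SO4), acetone–H2O, rt
Reagents that add atoms: potassium peroxymonosulfate KHSO5, [K+].[O-]S(=O)(=O)OO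
Why: Iridium-catalysed C–H borylation is sterically governed and should occur only at C4, the one ring C–H with no ortho substituent (C3 is flanked by OMe, C5 by propyl), and oxidation of the C–B bond then places the hydroxyl on the same carbon (borylation–oxidation sequence).

Step 6
Reactants: 4 2,2-dimethyl-6-(2,4-dioxononyl)-4H-1,3-dioxin-4-one; 9 tert-butyl 4-hydroxy-2-methoxy-6-propylbenzoate
Product: 13 tert-butyl 4-[(2,4-dihydroxy-6-pentylbenzoyl)oxy]-2-methoxy-6-propylbenzoate, via acylketene 10 (not isolated), via triketo aryl ester 11 (not isolated), via aldol carbinol 12 (not isolated)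
Conditions: 9 (1.5 equiv), PhMe (concentrated), 110 °C; then Et3N, CH2Cl2, rt; then AcOH
Reagents that add atoms: none
Why: Heating 4 expels acetone by a retro-hetero-Diels–Alder reaction to give acylketene 10, whose ketene carbon is attacked by the phenol oxygen of 9 to give the 3,5,7-trioxo aryl ester 11; Et3N then enolises C2 (between ester and ketone), which adds to the C7 ketone to give carbinol 12, and loss of water with enolisation of the C3 and C5 ketones gives the benzene ring of 13. The closest known reaction type is the dioxinone thermolysis–ketene capture–cycloaromatisation cascade used for resorcylate esters of alcohols, together with the known capture of acylketenes by phenols to give aryl beta-keto esters. The one ring closed is ring A, by a 6-(enolendo)-exo-trig aldol addition that forms the C1–C6 bond of the arene (C2–C7 of the chain), and the order of the chain fixes the pattern: ester carbon on C1, hydroxyls at C2 and C4, pentyl at C6. No stereocentre remains, since the two sp3 centres of 12 form without control and are erased on aromatisation. Two selectivities are needed: capture of 10 by the phenol must outrun lactonisation of 10 onto its own enol oxygen (a 4-hydroxy-2-pyrone), which the excess of 9, the high concentration and the absence of any other O–H or N–H group should secure; and the aldol must outrun Claisen-type attack of C6 on the aryl ester or loss of the aryloxide, which the mild amine base in an aprotic medium, the higher electrophilicity of the non-enolised C7 ketone and the irreversible dehydration to the arene should secure.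

Step 7
Reactants: 13 tert-butyl 4-[(2,4-dihydroxy-6-pentylbenzoyl)oxy]-2-methoxy-6-propylbenzoate
Product: 14 tert-butyl 4-[(2-hydroxy-4-methoxy-6-pentylbenzoyl)oxy]-2-methoxy-6-propylbenzoate
Conditions: MeI (1.1 equiv), K2CO3 (1.1 equiv), acetone, rt
Reagents that add atoms: iodomethane, CI
Why: In this Williamson etherification the 4-hydroxyl of ring A is the more acidic and unchelated one, while the 2-hydroxyl is held in a hydrogen bond to the ester carbonyl, so one equivalent of MeI should methylate only O4.

Step 8
Reactants: 14 tert-butyl 4-[(2-hydroxy-4-methoxy-6-pentylbenzoyl)oxy]-2-methoxy-6-propylbenzoate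
Product: 15 4-[(2-hydroxy-4-methoxy-6-pentylbenzoyl)oxy]-2-methoxy-6-propylbenzoic acid
Conditions: TFA–CH2Cl2 (1:4), 0 °C to rt
Reagents that add atoms: none
Why: Acidolysis of the tert-butyl ester proceeds by alkyl–oxygen cleavage with loss of isobutene, which is indifferent to hindrance at the acyl carbon and should leave the aryl ester, the aryl methyl ethers and the phenol untouched.

**Compound list**

1 | 2,2,6-trimethyl-4H-1,3-dioxin-4-one | CC1=CC(=O)OC(C)(C)O1 | starting material
2 | 2,2-dimethyl-6-(2-oxopropyl)-4H-1,3-dioxin-4-one | CC(=O)CC1=CC(=O)OC(C)(C)O1 | intermediate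
3 | N-methoxy-N-methylhexanamide | CCCCCC(=O)N(C)OC | starting material
4 | 2,2-dimethyl-6-(2,4-dioxononyl)-4H-1,3-dioxin-4-one | CCCCCC(=O)CC(=O)CC1=CC(=O)OC(C)(C)O1 | intermediate
5 | 2-methoxy-6-methylbenzoic acid | COc1cccc(C)c1C(=O)O | starting material
6 | 2-methoxy-6-propylbenzoic acid | CCCc1cccc(OC)c1C(=O)O | intermediate
7 | tert-butyl 2-methoxy-6-propylbenzoate | CCCc1cccc(OC)c1C(=O)OC(C)(C)C | intermediate
8 | tert-butyl 2-methoxy-6-propyl-4-(4,4,5,5-tetramethyl-1,3,2-dioxaborolan-2-yl)benzoate | CCCc1cc(B2OC(C)(C)C(C)(C)O2)cc(OC)c1C(=O)OC(C)(C)C | intermediate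
9 | tert-butyl 4-hydroxy-2-methoxy-6-propylbenzoate | CCCc1cc(O)cc(OC)c1C(=O)OC(C)(C)C | intermediate
10 | 3,5,7-trioxododec-1-en-1-one (acylketene) | CCCCCC(=O)CC(=O)CC(=O)C=C=O | intermediate
11 | tert-butyl 2-methoxy-6-propyl-4-[(3,5,7-trioxododecanoyl)oxy]benzoate | CCCCCC(=O)CC(=O)CC(=O)CC(=O)Oc1cc(CCC)c(C(=O)OC(C)(C)C)c(OC)c1 | intermediate
12 | tert-butyl 4-[(2-hydroxy-4,6-dioxo-2-pentylcyclohexane-1-carbonyl)oxy]-2-methoxy-6-propylbenzoate (mixture of stereoisomers) | CCCCCC1(O)CC(=O)CC(=O)C1C(=O)Oc1cc(CCC)c(C(=O)OC(C)(C)C)c(OC)c1 | intermediate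
13 | tert-butyl 4-[(2,4-dihydroxy-6-pentylbenzoyl)oxy]-2-methoxy-6-propylbenzoate | CCCCCc1cc(O)cc(O)c1C(=O)Oc1cc(CCC)c(C(=O)OC(C)(C)C)c(OC)c1 | intermediate
14 | tert-butyl 4-[(2-hydroxy-4-methoxy-6-pentylbenzoyl)oxy]-2-methoxy-6-propylbenzoate | CCCCCc1cc(OC)cc(O)c1C(=O)Oc1cc(CCC)c(C(=O)OC(C)(C)C)c(OC)c1 | intermediate
15 | 4-[(2-hydroxy-4-methoxy-6-pentylbenzoyl)oxy]-2-methoxy-6-propylbenzoic acid | CCCCCc1cc(OC)cc(O)c1C(=O)Oc1cc(CCC)c(C(=O)O)c(OC)c1 | target

**Count and risks**

Total step count: 8. Longest linear sequence: 6 steps (5 → 6 → 7 → 9 → 13 → 14 → 15, steps 3 to 8); the dioxinone arm (steps 1 and 2) joins at step 6.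

Steps most likely to fail:

1. Step 6. The acylketene may be consumed by ring closure onto its own enol oxygen before the electron-poor phenol adds. The amine may also trigger loss of the aryloxide or a Claisen-type closure onto the activated aryl ester in place of the aldol. The fallback sets out from 4 and 9 and comes back at 14, so that step 7 is not needed. Compound 4 is cycloaromatised on its own with Et3N in CH2Cl2 at rt, where the dioxinone ring stays closed, to 7-hydroxy-2,2-dimethyl-5-pentyl-4H-1,3-benzodioxin-4-one F1. Its only phenol is methylated (MeI, K2CO3, acetone) to 7-methoxy-2,2-dimethyl-5-pentyl-4H-1,3-benzodioxin-4-one F2. The acetonide lactone is opened with KOH in aqueous DMSO at 80 °C to 2-hydroxy-4-methoxy-6-pentylbenzoic acid F3. F3 is joined to 9 by a carbodiimide esterification (dicyclohexylcarbodiimide, toluene, rt), which should give 14. Ring construction and ester formation are thereby separated.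

2. Step 2. Dianion formation may be incomplete, the acidic product may quench unreacted dianion, or acylation may occur at oxygen. The fallback sets out from 1 and comes back at 4. The dienolate of 1 (LiN(SiMe3)2, THF, −78 °C) is acylated with allyl 3-chloro-3-oxopropanoate to allyl 4-(2,2-dimethyl-4-oxo-4H-1,3-dioxin-6-yl)-3-oxobutanoate F4. Soft enolisation with MgCl2 and pyridine in CH2Cl2 and C-acylation with hexanoyl chloride at the carbon between ketone and ester should give allyl 2-[(2,2-dimethyl-4-oxo-4H-1,3-dioxin-6-yl)acetyl]-3-oxooctanoate F5. Pd(PPh3)4 (zerovalent palladium) with morpholine in THF removes the allyl group, and the liberated beta-keto acid loses carbon dioxide to give 4.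

3. Step 7. The chelated 2-hydroxyl may also be alkylated once the first phenoxide has reacted, or carbonate may induce transacylation or cleavage of the aryl ester. The fallback sets out from 13 and comes back at 14. Phenoxide alkylation is replaced by a Mitsunobu etherification with methanol (PPh3, diisopropyl azodicarboxylate, THF, 0 °C to rt). No free phenoxide is present, and only the more acidic, unchelated 4-hydroxyl should act as the pronucleophile. This fallback makes no new compound (F0).

**Further compounds**

F1 | step 6 | 7-hydroxy-2,2-dimethyl-5-pentyl-4H-1,3-benzodioxin-4-one | CCCCCc1cc(O)cc2OC(C)(C)OC(=O)c12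
F2 | step 6 | 7-methoxy-2,2-dimethyl-5-pentyl-4H-1,3-benzodioxin-4-one | CCCCCc1cc(OC)cc2OC(C)(C)OC(=O)c12
F3 | step 6 | 2-hydroxy-4-methoxy-6-pentylbenzoic acid | CCCCCc1cc(OC)cc(O)c1C(=O)O
F4 | step 2 | allyl 4-(2,2-dimethyl-4-oxo-4H-1,3-dioxin-6-yl)-3-oxobutanoate | C=CCOC(=O)CC(=O)CC1=CC(=O)OC(C)(C)O1
F5 | step 2 | allyl 2-[(2,2-dimethyl-4-oxo-4H-1,3-dioxin-6-yl)acetyl]-3-oxooctanoate | CCCCCC(=O)C(C(=O)OCC=C)C(=O)CC1=CC(=O)OC(C)(C)O1
F0 | step 7 | none | none
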